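The tricycle is traced to a chrysanthenone-type 2-vinylcyclobutanone. In the key step the quaternary carbon C4 leaves the ketone α-carbon C7 and rebonds to the vinyl terminus C9. This [1,3] shift expands the cyclobutanone ring C4–C5–C6–C7 by two atoms to the cyclohexenone ring C4–C5–C6–C7–C8–C9, closes the cyclobutane C4–C5–C10–C9 and brings the double bond into conjugation (C7=C8); it exploits that C7 and C9 are both 1,3 to C5, the carbon holding C4. The precursor, a bicyclo[3.1.1]hept-2-en-6-one fused to the seven-membered ring that already carries both tiglates, comes from an intramolecular vinylketene–alkene cycloaddition on a cycloheptene made by Ireland–Claisen rearrangement, aldol chemistry and ring-closing metathesis.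

Key step: step 16

Numbering used for all compounds (target positions): C1 = CH(OTig) next to CMe2, C2 = CH2, C3 = CH(OTig) next to the quaternary carbon, C4 = quaternary C(CH3), C5 = CH α to the ketone, C6 = C=O, C7 = =CH, C8 = =C(CH3), C9 = ring CH next to C8, C10 = CH next to CMe2, C11 = CMe2; OTig = (2E)-2-methylbut-2-enoate.

In step 7 the Ipc2BCl enantiomer is chosen to direct the methyl ketone enolate to the re face of methacrolein.

Step 1
Reactants: 1 (R)-but-3-yn-2-ol
Product: 2 (4R)-pent-2-yne-1,4-diol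
Conditions: n-BuLi (2.1 equiv), THF, −78 °C; (CH2O)n, −78 °C → rt; aq NH4Cl
Reagents that add atoms: paraformaldehyde (formaldehyde unit), C=O
Why: The lithium acetylide of the O-lithiated alcohol adds to formaldehyde (acetylide hydroxymethylation), and the carbinol stereocentre is not touched.

Step 2
Reactants: 2 (4R)-pent-2-yne-1,4-diol
Product: 3 (2E,4R)-pent-2-ene-1,4-diol
Conditions: LiAlH4, THF, 0 °C → reflux; aqueous NaOH work-up
Reagents that add atoms: none
Why: Hydroxyl-directed trans-hydroalumination of the propargylic alcohol (LiAlH4 reduction) should give the (E)-alkene only.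

Step 3
Reactants: 3 (2E,4R)-pent-2-ene-1,4-diol
Product: 4 (2R,3E)-5-[(tert-butyldiphenylsilyl)oxy]pent-3-en-2-ol
Conditions: TBDPSCl (1.0 equiv), imidazole, CH2Cl2, −20 → 0 °C
Reagents that add atoms: tert-butyl(chloro)diphenylsilane, CC(C)(C)[Si](Cl)(c1ccccc1)c1ccccc1
Why: The bulky silyl chloride should select the primary over the secondary allylic hydroxyl (silyl ether protection).

Step 4
Reactants: 4 (2R,3E)-5-[(tert-butyldiphenylsilyl)oxy]pent-3-en-2-ol, 5 2-methylpropanoyl chloride
Product: 6 (2R,3E)-5-[(tert-butyldiphenylsilyl)oxy]pent-3-en-2-yl 2-methylpropanoate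
Conditions: pyridine, DMAP (cat.), CH2Cl2, 0 °C → rt
Reagents that add atoms: none
Why: DMAP-catalysed O-acylation of the secondary alcohol proceeds with retention at the carbinol carbon.

Step 5
Reactants: 6 (2R,3E)-5-[(tert-butyldiphenylsilyl)oxy]pent-3-en-2-yl 2-methylpropanoate
Product: 8 (3S,4E)-3-{[(tert-butyldiphenylsilyl)oxy]methyl}-2,2-dimethylhex-4-enoic acid, via trimethylsilyl ketene acetal 7 (not isolated)
Conditions: LiN(i-Pr)2, TMSCl, Et3N, THF, −78 °C → 60 °C; then H2O/MeOH, dilute HCl, 0 °C
Reagents that add atoms: none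
Why: Ireland–Claisen rearrangement through a chair transition state with the carbinol methyl equatorial transfers the (R)-carbinol chirality to the new C10 stereocentre (S), builds the C10–C11 bond next to the quaternary carbon and leaves an (E)-propenyl group; the dimethyl ketene acetal has no geometry issue.

Step 6
Reactants: 8 (3S,4E)-3-{[(tert-butyldiphenylsilyl)oxy]methyl}-2,2-dimethylhex-4-enoic acid
Product: 9 (4S,5E)-4-{[(tert-butyldiphenylsilyl)oxy]methyl}-3,3-dimethylhept-5-en-2-one
Conditions: MeLi (2.5 equiv), Et2O, 0 °C → rt; aq NH4Cl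
Reagents that add atoms: methyllithium, [Li]C
Why: Addition of methyllithium to the lithium carboxylate gives a gem-dialkoxide that collapses to the methyl ketone only on work-up (ketone synthesis from a carboxylic acid and an organolithium).

Step 7
Reactants: 9 (4S,5E)-4-{[(tert-butyldiphenylsilyl)oxy]methyl}-3,3-dimethylhept-5-en-2-one, 10 2-methylprop-2-enal (methacrolein)
Product: 12 (3R,7S,8E)-7-{[(tert-butyldiphenylsilyl)oxy]methyl}-3-hydroxy-2,6,6-trimethyldeca-1,8-dien-5-one, via diisopinocampheylboron enolate 11 (not isolated)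
Conditions: Ipc2BCl (the enantiomer that delivers 12), Et3N, Et2O, 0 °C; 10, −78 → −20 °C; then pH 7 buffer, MeOH, H2O2
Reagents that add atoms: none
Why: Paterson aldol reaction: enolisation is possible only toward the methyl group (the other α-carbon is quaternary) and the isopinocampheyl ligands should direct the enolate to the re face of methacrolein, setting C3 as R.

Step 8
Reactants: 12 (3R,7S,8E)-7-{[(tert-butyldiphenylsilyl)oxy]methyl}-3-hydroxy-2,6,6-trimethyldeca-1,8-dien-5-one
Product: 13 (3R,5R,7S,8E)-7-{[(tert-butyldiphenylsilyl)oxy]methyl}-2,6,6-trimethyldeca-1,8-diene-3,5-diol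
Conditions: Me4NBH(OAc)3, MeCN/AcOH, −30 °C
Reagents that add atoms: none
Why: Evans–Saksena reduction: the C3 hydroxyl binds boron and delivers hydride intramolecularly to the C1 ketone through a chair transition state, which should give the 1,3-anti diol (C1 R).

Step 9
Reactants: 13 (3R,5R,7S,8E)-7-{[(tert-butyldiphenylsilyl)oxy]methyl}-2,6,6-trimethyldeca-1,8-diene-3,5-diol, 14 (2E)-2-methylbut-2-enoyl chloride (tigloyl chloride)
Product: 15 (3R,5R,7S,8E)-7-{[(tert-butyldiphenylsilyl)oxy]methyl}-2,6,6-trimethyldeca-1,8-diene-3,5-diyl bis[(2E)-2-methylbut-2-enoate]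
Conditions: 14 (3 equiv), pyridine, DMAP, CH2Cl2, 0 → 40 °C
Reagents that add atoms: none
Why: DMAP-catalysed acylation should esterify both secondary alcohols, and the (E)-tiglate is the stable ester geometry.

Step 10
Reactants: 15 (3R,5R,7S,8E)-7-{[(tert-butyldiphenylsilyl)oxy]methyl}-2,6,6-trimethyldeca-1,8-diene-3,5-diyl bis[(2E)-2-methylbut-2-enoate]
Product: 16 (1R,4S,6R)-4-{[(tert-butyldiphenylsilyl)oxy]methyl}-2,5,5-trimethylcyclohept-2-ene-1,6-diyl bis[(2E)-2-methylbut-2-enoate]
Conditions: second-generation Grubbs catalyst RuCl2(=CHPh)(PCy3)(H2IMes) (5 mol%), toluene (0.005 M), 80 °C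
Reagents that add atoms: none
Why: Ring-closing metathesis between the isopropenyl and propenyl groups should form the trisubstituted cycloheptene C4=C5 with loss of propene, while the electron-poor trisubstituted tiglate alkenes stay out.

Step 11
Reactants: 16 (1R,4S,6R)-4-{[(tert-butyldiphenylsilyl)oxy]methyl}-2,5,5-trimethylcyclohept-2-ene-1,6-diyl bis[(2E)-2-methylbut-2-enoate]
Product: 17 (1R,4S,6R)-4-(hydroxymethyl)-2,5,5-trimethylcyclohept-2-ene-1,6-diyl bis[(2E)-2-methylbut-2-enoate]
Conditions: HF·pyridine, pyridine, THF, 0 °C → rt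
Reagents that add atoms: none
Why: Buffered fluoride cleaves the silyl ether (desilylation) without touching the esters.

Step 12
Reactants: 17 (1R,4S,6R)-4-(hydroxymethyl)-2,5,5-trimethylcyclohept-2-ene-1,6-diyl bis[(2E)-2-methylbut-2-enoate]
Product: 18 (1R,4S,6R)-4-formyl-2,5,5-trimethylcyclohept-2-ene-1,6-diyl bis[(2E)-2-methylbut-2-enoate]
Conditions: Dess–Martin periodinane, NaHCO3, CH2Cl2, 0 °C → rt
Reagents that add atoms: none
Why: Dess–Martin oxidation under buffered, non-basic conditions should give the β,γ-unsaturated aldehyde without epimerisation at C10 or migration of the double bond.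

Step 13
Reactants: 18 (1R,4S,6R)-4-formyl-2,5,5-trimethylcyclohept-2-ene-1,6-diyl bis[(2E)-2-methylbut-2-enoate], 19 ethyl(triphenyl)phosphonium iodide
Product: 20 (Z)-vinyl iodide: cycloheptene 18 in which CHO is replaced by (Z)-CH=C(CH3)I (iodine cis to C10; ring configurations unchanged)
Conditions: 19, n-BuLi, THF, 0 °C; I2, −78 °C; NaN(SiMe3)2, −78 °C; then 18, −78 → −30 °C
Reagents that add atoms: iodine, II
Why: Stork–Zhao-type Wittig olefination with the α-iodoethylidene ylide should give the (Z)-2-iodoalkene, which fixes the C8=C9 geometry needed later.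

Step 14
Reactants: 20 (Z)-vinyl iodide, 21 ethoxyethyne
Product: 22 enynyl ethyl ether: as 20 with iodine replaced by C≡C–OEt (C10–C9H=C8(CH3)–C7≡C6–OEt, alkynyl cis to C10)
Conditions: 21, n-BuLi, THF, −78 °C; ZnCl2, −78 → 0 °C; then 20, Pd(PPh3)4 (5 mol%), THF, rt
Reagents that add atoms: none
Why: Negishi coupling of the alkynylzinc reagent with the vinyl iodide proceeds with retention of alkene geometry, and oxidative addition to the vinyl iodide should outrun ionisation of the hindered allylic ester.

Step 15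
Reactants: 22 enynyl ethyl ether
Product: 24 tricyclic cyclobutanone (bicyclo[3.1.1]hept-2-en-6-one C5–C6(=O)–C7 / C4 / C8=C9–C10 whose C4 bridge, CH3 toward the carbonyl bridge, is tied to C10 through C3(OTig)–C2–C1(OTig)–C11Me2), via vinylketene 23 (not isolated)
Conditions: degassed toluene (0.005 M), 125 °C, sealed tube
Reagents that add atoms: none
Why: Retro-ene loss of ethene from the alkynyl ether gives the vinylketene, whose intramolecular ketene–alkene [2+2] cycloaddition should bond the carbonyl carbon C6 to the less substituted C5 and C7 to C4 (bridged mode of a three-atom tether) on the alkene face cis to the C10 side chain, setting C4, C5 and C7.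

Step 16
Reactants: 24 tricyclic cyclobutanone
Product: 25 CNP0236543.5 (target bis-tiglate)
Conditions: EtAlCl2 (3.5 equiv), CH2Cl2, −78 → −20 °C; aq Rochelle salt
Reagents that add atoms: none
Why: Proposed new method: EtAlCl2 bound to the cyclobutanone oxygen should trigger heterolysis of the strained C4–C7 bond, which is aligned with the C8=C9 π bond, to a contact ion pair of the tertiary C4 cation and the aluminium dienolate O–C6=C7–C8=C9, and collapse at the γ-carbon C9 instead of C7 gives the target in a formal [1,3] carbon shift. The closest known reaction types are the vinylcyclobutane–cyclohexene rearrangement (the thermal [1,3] shift that racemises α-pinene), the Lewis-acid opening of donor-substituted cyclobutanones to zwitterions and γ-selective reactions of aluminium dienolates. The step expands the four-membered ring C4–C5–C6–C7 by C8 and C9 to the cyclohexenone (6-endo with respect to C8=C9) and closes the cyclobutane C4–C5–C10–C9 (4-exo with respect to C8=C9). C9 becomes a stereocentre and C4 keeps its configuration, because the cation stays bound to C5 on the face of the six-membered ring fixed by the cis fusion C5–C10, from which C7 and C9 (both 1,3 to C5) are equally reachable. The step needs γ- over α-recombination and recombination over proton loss: α-closure only regenerates 24, which re-ionises, whereas γ-closure gives the conjugated enone, the better Lewis base and expected thermodynamic sink, and the non-basic chloroaluminate medium at low temperature disfavours elimination.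

Compound list
1 | (R)-but-3-yn-2-ol | C[C@@H](O)C#C | starting material
2 | (4R)-pent-2-yne-1,4-diol | C[C@@H](O)C#CCO | intermediate
3 | (2E,4R)-pent-2-ene-1,4-diol | C[C@@H](O)/C=C/CO | intermediate
4 | (2R,3E)-5-[(tert-butyldiphenylsilyl)oxy]pent-3-en-2-ol | C[C@@H](O)/C=C/CO[Si](c1ccccc1)(c1ccccc1)C(C)(C)C | intermediate
5 | 2-methylpropanoyl chloride (isobutyryl chloride) | CC(C)C(Cl)=O | starting material
6 | (2R,3E)-5-[(tert-butyldiphenylsilyl)oxy]pent-3-en-2-yl 2-methylpropanoate | CC(C)C(=O)O[C@H](C)/C=C/CO[Si](c1ccccc1)(c1ccccc1)C(C)(C)C | intermediate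
7 | trimethylsilyl ketene acetal of 6 | CC(C)=C(O[Si](C)(C)C)O[C@H](C)/C=C/CO[Si](c1ccccc1)(c1ccccc1)C(C)(C)C | intermediate (not isolated)
8 | (3S,4E)-3-{[(tert-butyldiphenylsilyl)oxy]methyl}-2,2-dimethylhex-4-enoic acid | OC(=O)C(C)(C)[C@@H](CO[Si](c1ccccc1)(c1ccccc1)C(C)(C)C)/C=C/C | intermediate
9 | (4S,5E)-4-{[(tert-butyldiphenylsilyl)oxy]methyl}-3,3-dimethylhept-5-en-2-one | CC(=O)C(C)(C)[C@@H](CO[Si](c1ccccc1)(c1ccccc1)C(C)(C)C)/C=C/C | intermediate
10 | 2-methylprop-2-enal (methacrolein) | CC(=C)C=O | starting material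
11 | diisopinocampheylboron enolate of 9 (enolised toward the methyl group; the SMILES omits the configuration of the isopinocampheyl ligands) | C=C(OB(C1CC2CC(C1C)C2(C)C)C1CC2CC(C1C)C2(C)C)C(C)(C)[C@@H](CO[Si](c1ccccc1)(c1ccccc1)C(C)(C)C)/C=C/C | intermediate (not isolated)
12 | (3R,7S,8E)-7-{[(tert-butyldiphenylsilyl)oxy]methyl}-3-hydroxy-2,6,6-trimethyldeca-1,8-dien-5-one | C=C(C)[C@H](O)CC(=O)C(C)(C)[C@@H](CO[Si](c1ccccc1)(c1ccccc1)C(C)(C)C)/C=C/C | intermediate
13 | (3R,5R,7S,8E)-7-{[(tert-butyldiphenylsilyl)oxy]methyl}-2,6,6-trimethyldeca-1,8-diene-3,5-diol (anti-1,3-diol) | C=C(C)[C@H](O)C[C@@H](O)C(C)(C)[C@@H](CO[Si](c1ccccc1)(c1ccccc1)C(C)(C)C)/C=C/C | intermediate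
14 | (2E)-2-methylbut-2-enoyl chloride (tigloyl chloride) | C/C=C(\C)C(Cl)=O | starting material
15 | bis-tiglate of 13 | C=C(C)[C@H](OC(=O)/C(C)=C/C)C[C@@H](OC(=O)/C(C)=C/C)C(C)(C)[C@@H](CO[Si](c1ccccc1)(c1ccccc1)C(C)(C)C)/C=C/C | intermediate
16 | (1R,4S,6R)-4-{[(tert-butyldiphenylsilyl)oxy]methyl}-2,5,5-trimethylcyclohept-2-ene-1,6-diyl bis[(2E)-2-methylbut-2-enoate] (C10 substituent cis to the C1 ester, trans to the C3 ester) | CC1=C[C@H](CO[Si](c2ccccc2)(c2ccccc2)C(C)(C)C)C(C)(C)[C@H](OC(=O)/C(C)=C/C)C[C@H]1OC(=O)/C(C)=C/C | intermediate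
17 | (1R,4S,6R)-4-(hydroxymethyl)-2,5,5-trimethylcyclohept-2-ene-1,6-diyl bis[(2E)-2-methylbut-2-enoate] | CC1=C[C@H](CO)C(C)(C)[C@H](OC(=O)/C(C)=C/C)C[C@H]1OC(=O)/C(C)=C/C | intermediate
18 | (1R,4S,6R)-4-formyl-2,5,5-trimethylcyclohept-2-ene-1,6-diyl bis[(2E)-2-methylbut-2-enoate] | CC1=C[C@H](C=O)C(C)(C)[C@H](OC(=O)/C(C)=C/C)C[C@H]1OC(=O)/C(C)=C/C | intermediate
19 | ethyl(triphenyl)phosphonium iodide | CC[P+](c1ccccc1)(c1ccccc1)c1ccccc1.[I-] | starting material
20 | (Z)-vinyl iodide: 18 with CHO replaced by (Z)-CH=C(CH3)I, iodine cis to C10 | CC1=C[C@H](/C=C(/C)I)C(C)(C)[C@H](OC(=O)/C(C)=C/C)C[C@H]1OC(=O)/C(C)=C/C | intermediate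
21 | ethoxyethyne | CCOC#C | starting material
22 | enynyl ethyl ether: 20 with iodine replaced by ethoxyethynyl | CC1=C[C@H](/C=C(/C)C#COCC)C(C)(C)[C@H](OC(=O)/C(C)=C/C)C[C@H]1OC(=O)/C(C)=C/C | intermediate
23 | vinylketene: C10–C9H=C8(CH3)–C7H=C6=O on the cycloheptene of 16, ketene cis to C10 | CC1=C[C@H](/C=C(/C)C=C=O)C(C)(C)[C@H](OC(=O)/C(C)=C/C)C[C@H]1OC(=O)/C(C)=C/C | intermediate (not isolated)
24 | tricyclic cyclobutanone (chrysanthenone type; cyclobutanone C4–C5–C6–C7, alkene C8=C9, cis-fused seven-membered ring C4–C3–C2–C1–C11–C10–C5) | CC1=C[C@@H]2C(C)(C)[C@H](OC(=O)/C(C)=C/C)C[C@@H](OC(=O)/C(C)=C/C)[C@]3(C)[C@H]1C(=O)[C@H]23 | intermediate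
25 | CNP0236543.5 | C/C=C(\C)C(=O)O[C@@H]1C[C@@H](OC(=O)/C(C)=C/C)[C@@]2(C)[C@@H]3C(=O)C=C(C)[C@H]2[C@@H]3C1(C)C | target

Total step count: 16. Longest linear sequence: 16 steps (1 → 25).

Steps most likely to fail

1. Step 16 (Proposed new method). After ionisation, the C4 cation may lose a proton, take a hydride from C3 or be captured by the neighbouring C3 ester carbonyl faster than it recombines at C9, or the equilibrium may not favour the enone. The fallback sets out from 24 and comes back at 25, using the neutral, thermal form of the same ring expansion on a substrate that can no longer revert to a ketene. The ketone of 24 is reduced (NaBH4, MeOH, −40 °C) to the C6 cyclobutanol F1 (hydride from the alkene side; the C6 configuration is lost later) and silylated (TBSOTf, 2,6-lutidine, CH2Cl2) to the silyl ether F2, a plain pinene-type vinylcyclobutane. Its thermal vinylcyclobutane–cyclohexene rearrangement (the [1,3] carbon shift known from α-pinene; o-dichlorobenzene at about 230 °C or flash vacuum thermolysis) should give the ring-expanded allylic silyl ether F3. HF·pyridine frees the allylic alcohol F4, and Dess–Martin oxidation gives 25.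

2. Step 15. The ketene may add sluggishly to an alkene deactivated by the allylic ester, may escape by a [1,5]-hydrogen shift from C10, or may close in the fused instead of the bridged sense. The fallback sets out from 20 and comes back at 24, replacing the ketene by a more electrophilic keteniminium ion. Coupling of 20 with the zinc enolate BrZnCH2C(O)NMe2 (from 2-bromo-N,N-dimethylacetamide and zinc; Pd(dba)2, P(t-Bu)3, THF) gives the β,γ-unsaturated amide F5. Tf2O and 2,4,6-collidine in 1,2-dichloroethane (−20 → 80 °C) convert it into the vinylketeniminium triflate F6, whose intramolecular [2+2] cycloaddition gives the cyclobutaniminium triflate F7. Aqueous NaHCO3 hydrolyses F7 to 24.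

3. Step 13. The hindered, α-branched aldehyde may convert poorly, epimerise or conjugate under the basic ylide conditions, and control of the alkene geometry may be weak. The fallback sets out from 18 and comes back at 22, building the trisubstituted alkene by two stereoretentive couplings. The first stage of the Corey–Fuchs reaction (CBr4, PPh3, 2,6-lutidine, CH2Cl2, 0 °C) gives the 1,1-dibromoalkene F8. The bromine trans to the ring is replaced selectively by methyl (MeZnCl, Pd(PPh3)4, THF) to give the (Z)-2-bromoalkene F9. Negishi coupling of F9 with (ethoxyethynyl)zinc chloride as in step 14 gives 22.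

Further compounds
F1 | step 16 | C6 cyclobutanol from reduction of 24 (OH on the side of the C4 methyl) | CC1=C[C@@H]2C(C)(C)[C@H](OC(=O)/C(C)=C/C)C[C@@H](OC(=O)/C(C)=C/C)[C@]3(C)[C@H]1[C@@H](O)[C@H]23
F2 | step 16 | tert-butyldimethylsilyl ether of F1 | CC1=C[C@@H]2C(C)(C)[C@H](OC(=O)/C(C)=C/C)C[C@@H](OC(=O)/C(C)=C/C)[C@]3(C)[C@H]1[C@@H](O[Si](C)(C)C(C)(C)C)[C@H]23
F3 | step 16 | ring-expanded allylic silyl ether (target skeleton with C6 as CH–OTBS) | C/C=C(\C)C(=O)O[C@@H]1C[C@@H](OC(=O)/C(C)=C/C)[C@@]2(C)[C@@H]3[C@H](O[Si](C)(C)C(C)(C)C)C=C(C)[C@H]2[C@@H]3C1(C)C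
F4 | step 16 | C6 allylic alcohol of the target skeleton | C/C=C(\C)C(=O)O[C@@H]1C[C@@H](OC(=O)/C(C)=C/C)[C@@]2(C)[C@@H]3[C@H](O)C=C(C)[C@H]2[C@@H]3C1(C)C
F5 | step 15 | β,γ-unsaturated N,N-dimethylamide: 20 with iodine replaced by CH2C(O)NMe2 | CC1=C[C@H](/C=C(/C)CC(=O)N(C)C)C(C)(C)[C@H](OC(=O)/C(C)=C/C)C[C@H]1OC(=O)/C(C)=C/C
F6 | step 15 | vinylketeniminium triflate from F5 | CC1=C[C@H](/C=C(/C)C=C=[N+](C)C)C(C)(C)[C@H](OC(=O)/C(C)=C/C)C[C@H]1OC(=O)/C(C)=C/C.[O-]S(=O)(=O)C(F)(F)F
F7 | step 15 | cyclobutaniminium triflate (N,N-dimethyliminium of 24) | CC1=C[C@@H]2C(C)(C)[C@H](OC(=O)/C(C)=C/C)C[C@@H](OC(=O)/C(C)=C/C)[C@]3(C)[C@H]1C(=[N+](C)C)[C@H]23.[O-]S(=O)(=O)C(F)(F)F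
F8 | step 13 | 1,1-dibromoalkene: 18 with CHO replaced by CH=CBr2 | CC1=C[C@H](C=C(Br)Br)C(C)(C)[C@H](OC(=O)/C(C)=C/C)C[C@H]1OC(=O)/C(C)=C/C
F9 | step 13 | (Z)-2-bromoalkene: 18 with CHO replaced by (Z)-CH=C(CH3)Br, bromine cis to C10 | CC1=C[C@H](/C=C(/C)Br)C(C)(C)[C@H](OC(=O)/C(C)=C/C)C[C@H]1OC(=O)/C(C)=C/C
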